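# Proposed synthesis of (3R)-6,8-dihydroxy-3-[(9S)-9-hydroxyundecyl]-3,4-dihydro-1H-isochromen-1-one (19)

Numbering used throughout: isochromanone ring C1 (C=O), O2, C3, C4, C4a, C5–C8, C8a; side chain C1′–C11′ with the carbinol at C9′. Read from the SMILES, C3 is R and C9′ is S.

## The problem

- The skeleton is a 3,4-dihydroisocoumarin: a benzene ring (C4a–C8a) fused to a δ-lactone. The arene carries the C1 carboxyl on C8a, hydroxyls on C8 and C6, and the C4 methylene on C4a.
- There are only two stereocentres, C3 (R) in the lactone and C9′ (S) in the chain. Eight methylenes separate them, so neither can control the other and each must be brought in with absolute control.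
- Epimers that differ at centres ten atoms apart cannot be expected to separate, so any stereochemical leakage at either centre is permanent.
- C9′ is an ethyl/n-alkyl carbinol, a poor case for catalyst-controlled ketone reduction. Both carbinol carbons are, however, C-2 of a terminal epoxide opened at C-1 by carbon, and they have the same spatial sense along the chain. Both can therefore be taken from the chiral pool: (S)-1,2-epoxybutane and (R)-epichlorohydrin.
- The sensitive groups are two free phenols on an electron-rich ring, a base-labile lactone and a free secondary alcohol. The usual phenol methyl ethers would need BBr3-type cleavage in the presence of that alcohol and the lactone.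
- The feature that makes the key step possible: ring atoms C5–C6(O)–C7–C8(O) are an intact 1,3-dioxygenated four-carbon unit, and C4a/C8a–C1(=O)O is an intact 2-ynoate unit. The C3 oxygen is δ to C1. The benzene ring can therefore be made by [4+2] addition of a 1,3-bis(silyloxy)diene to a 5-hydroxy-2-ynoate, after which the lactone closes by itself.
- The arene is the only stereochemically silent part of the molecule. Building it last puts no stereocentre at risk and means the phenols never need a protecting-group step.

## Retrosynthesis

**19 ⇒ 18.** The lactone bond O2–C1 is cut. The C3 hydroxyl and the C1 methyl ester sit ortho on the arene, so six-membered closure needs only acid and proceeds with retention at C3. The cut is chosen so that C1 can travel through ring construction as an ordinary ester.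

**18 ⇒ 12 + 14 (through 15, 16 and 17).** Both ring bonds C4a–C5 and C8–C8a are cut, which takes the arene apart into ynoate 12 (C4a, C8a, C1) and diene 14 (C5–C8 plus a CMe2–CH2 bridge lost as 2-methylpropene).
- Against the neighbouring cuts: cutting C4–C4a or C8a–C1 keeps a purchased arene, but then the phenols must be protected, C1 must be added separately and the ethers removed at the end.
- Simplification: 12 is acyclic with one ester, one alkyne and both stereocentres. The product is the complete bicycle with free phenols.
- Demands on the forward reaction: regiocontrol, which the polarity of both partners supplies, and thermal tolerance of the silyl ethers.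

**12 ⇒ 9 + 10 (through 11).** The propargylic bond C4–C4a is cut. This places C3 in a terminal epoxide whose opening at CH2 cannot touch the stereocentre, and it installs the whole dienophile in one bond. A cut at C3–C4 (aldehyde plus propargyl nucleophile) would instead create C3 in the step and depend on reagent control. The forward reaction needs BF3 activation at −78 °C that spares the TBS ether.

**9 ⇒ 5 + 6 (through 7 and 8).** The bond C1′–C2′ is cut. (R)-Epichlorohydrin supplies C4, C3, C1′ and the C3 oxygen. The Grignard reagent must attack the epoxide CH2 and not CH2Cl; base then closes the new epoxide on the other side, leaving the configuration untouched.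

**5 ⇒ 4 ⇒ 1 + 2 (through 3).** The bond C7′–C8′ is cut. (S)-1,2-Epoxybutane supplies C8′–C11′ with the C9′ oxygen, and 1 supplies C2′–C7′. A C2-symmetric bis-epoxide would have homotopic ends and would differentiate only statistically. The Br/Cl difference in 1 orders the two epoxide openings and avoids that.

**14 ⇒ 13.** Two O–Si bonds are cut; the diene is one step from dimedone.

## Roads not taken

**Alternative 1:** the most obvious route, with the arene bought.
- Cut: C4–C4a, then C8a–C1.
- Forward key step: Cu-catalysed opening of 9 by a 3,5-dimethoxyphenyl metal gives (2R,11S)-1-(3,5-dimethoxyphenyl)-11-[(tert-butyldimethylsilyl)oxy]tridecan-2-ol A1. Ring halogenation and carbonylative lactonisation then give the 6,8-dimethoxy lactone A2, followed by O-demethylation.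
- Why the chosen plan is better: this route needs about four steps from 9 against two. The halogenation must distinguish two activated ring positions. The final ether cleavage needs boron or aluminium halides in the presence of the lactone and the secondary carbinol. The cycloaddition gives the free phenols directly, with regiochemistry fixed by polarity.

**Alternative 2:** C3 set last on a flat heterocycle.
- Cut: the C3–H and C4–H bonds.
- Forward key step: enantioselective hydrogenation of the C3=C4 bond of isocoumarin A4. A4 would come from Sonogashira coupling and 6-endo cyclisation of alkynol A3 (itself from an alkyne-zipper migration of its propargylic isomer) with a protected o-halo-resorcylate.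
- Why the chosen plan is better: C3 would rest on catalyst face selection alone, for a 3-n-alkyl-8-alkoxy substrate, and any leakage gives the inseparable (3S,9′S) epimer. The halo-resorcylate and the deprotection add steps. The chiral pool delivers C3 without a selectivity question.

**Alternative 3:** strain release.
- Cut: C3–C4 and C1–O2 together.
- Forward key step: thermal electrocyclic opening of benzocyclobutenone A5 to the o-quinoid ketene methide, then hetero-[4+2] addition to the C=O of aldehyde A6.
- Why the chosen plan is better: C3 would be formed in the cycloaddition on an unactivated, enolisable aldehyde with no control element within reach. Such aldehydes are poor heterodienophiles for this ketene, which can dimerise or undergo ene reactions instead. The methyl ethers would still have to be removed. In the chosen pericyclic step no stereocentre is formed at all.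

Key step: step 6

Assumption: compounds 1, 2, 6, 10 and 13 are taken as commercial, 2 and 6 in high enantiomeric purity.

## Route

Step 1
Reactants: 1 1-bromo-6-chlorohexane; 2 (S)-1,2-epoxybutane
Product: 4 (3S)-10-chlorodecan-3-ol, via 6-chlorohexylmagnesium bromide 3 (not isolated)
Conditions: Mg, THF, 20–30 °C; then CuI (5 mol%), 2, THF, −30 → 0 °C; aq. NH4Cl
Reagents that add atoms: none
Why: Magnesium inserts into C–Br in preference to the primary C–Cl, and the Cu(I)-catalysed Grignard opening of a terminal epoxide is an SN2 attack at the unsubstituted carbon, so the C–O centre of 2 is carried over unchanged as C9′ (S).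

Step 2
Reactants: 4 (3S)-10-chlorodecan-3-ol
Product: 5 tert-butyl{[(3S)-10-chlorodecan-3-yl]oxy}dimethylsilane
Conditions: TBSCl, imidazole, DMF, rt
Reagents that add atoms: tert-butyldimethylsilyl chloride, CC(C)(C)[Si](C)(C)Cl
Why: Standard silylation of a secondary alcohol; the TBS ether should survive Grignard formation, BF3 at −78 °C and neutral thermolysis, and it falls in the final acid stage.

Step 3
Reactants: 5 tert-butyl{[(3S)-10-chlorodecan-3-yl]oxy}dimethylsilane; 6 (R)-epichlorohydrin
Product: 9 (2R)-2-{(9S)-9-[(tert-butyldimethylsilyl)oxy]undecyl}oxirane, via {(8S)-8-[(tert-butyldimethylsilyl)oxy]decyl}magnesium chloride 7 (not isolated), via (2R,11S)-11-[(tert-butyldimethylsilyl)oxy]-1-chlorotridecan-2-ol 8 (not isolated)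
Conditions: Mg (BrCH2CH2Br-activated), THF, 60 °C; then CuI (10 mol%), 6, THF, −40 → −10 °C; aq. NH4Cl; then powdered NaOH, Et2O, rt
Reagents that add atoms: none
Why: Cu(I)-catalysed Grignard opening of epichlorohydrin at the epoxide CH2 gives chlorohydrin 8, and intramolecular Williamson closure then forms the new epoxide; C-2 of 6 is never a reacting centre, so its R configuration is retained and becomes C3.

Step 4
Reactants: 9 (2R)-2-{(9S)-9-[(tert-butyldimethylsilyl)oxy]undecyl}oxirane; 10 methyl propiolate
Product: 12 methyl (5R,14S)-14-[(tert-butyldimethylsilyl)oxy]-5-hydroxyhexadec-2-ynoate, via lithium methyl propiolate 11 (not isolated)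
Conditions: 10, n-BuLi, THF, −78 °C; BF3·OEt2; then 9, −78 °C; aq. NH4Cl at −78 °C
Reagents that add atoms: none
Why: Yamaguchi–Hirao alkynylation: the BF3-activated terminal epoxide is opened at CH2 by the lithium acetylide at −78 °C, which leaves the carbinol centre untouched and installs the complete dienophile in one C–C bond.

Step 5
Reactants: 13 dimedone
Product: 14 5,5-dimethyl-1,3-bis(trimethylsilyloxy)cyclohexa-1,3-diene
Conditions: TMSOTf (2.2 equiv), Et3N (2.5 equiv), Et2O, 0 °C → rt
Reagents that add atoms: trimethylsilyl trifluoromethanesulfonate, C[Si](C)(C)OS(=O)(=O)C(F)(F)F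
Why: Double soft enolisation and O-silylation of a cyclic 1,3-dione gives the 1,3-bis(silyloxy)diene; the reagent is used directly after filtration and distillation under inert gas.

Step 6
Reactants: 12 methyl (5R,14S)-14-[(tert-butyldimethylsilyl)oxy]-5-hydroxyhexadec-2-ynoate; 14 5,5-dimethyl-1,3-bis(trimethylsilyloxy)cyclohexa-1,3-diene
Product: 19 (3R)-6,8-dihydroxy-3-[(9S)-9-hydroxyundecyl]-3,4-dihydro-1H-isochromen-1-one, via O-trimethylsilyl ynoate 15 (not isolated), via bicyclo[2.2.2]octadiene adduct 16 (not isolated), via tetrasilylated methyl resorcylate 17 (not isolated), via desilylated methyl resorcylate 18 (not isolated)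
Conditions: BSA (1.2 equiv), PhMe, rt; 14 (3 equiv), neat, 140–150 °C, sealed tube; then TsOH·H2O (cat.), MeOH, rt; then PhMe, 80 °C
Reagents that add atoms: none
Why: A normal-electron-demand Diels–Alder reaction between the electron-rich bis(silyloxy)diene 14 and the electron-poor 2-ynoate 15 is followed by retro-Diels–Alder loss of the CMe2–CH2 bridge of 16 as 2-methylpropene; the closest known reaction type is this same Diels–Alder/retro-Diels–Alder cycloaromatisation of 2-ynoate esters, macrocyclic ones included, with 1,3-bis(trimethylsilyloxy)cyclohexa-1,3-dienes to give 6-alkyl-2,4-dihydroxybenzoates. The selectivity the step needs is regiochemical: diene C4, β to the C3 silyloxy group and vinylogously δ to the C1 silyloxy group, carries the largest HOMO coefficient and bonds to the ynoate β-carbon (future C4a), so the oxygenated terminus C1 bonds to the α-carbon (future C8a) and the oxygens arrive on C8 and C6 only. The benzene ring is closed by the concerted [4+2] addition and made aromatic by the [4+2] cycloreversion, which is irreversible because the alkene leaves as a gas. The lactone is then closed by 6-exo-trig acyl substitution of the freed C3 hydroxyl at the ester carbon C1 of 18, favoured by the ortho arrangement on the new arene. No stereocentre is formed: the bridgehead centres of 16 vanish on aromatisation, and C3 and C9′ are spectators, being neither enolisable nor benzylic, while lactonisation occurs at C1 with retention at C3. In-situ O-silylation with BSA keeps the free hydroxyl from protodesilylating the diene, and the single acid stage removes all four silyl groups, so the phenols never need a separate protecting-group step. Dimedone from the excess diene should be removed by a bicarbonate wash.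

## Compound list

1 | 1-bromo-6-chlorohexane | ClCCCCCCBr | starting material
2 | (S)-1,2-epoxybutane | CC[C@H]1CO1 | starting material
3 | 6-chlorohexylmagnesium bromide | ClCCCCCC[Mg]Br | intermediate
4 | (3S)-10-chlorodecan-3-ol | CC[C@H](O)CCCCCCCCl | intermediate
5 | tert-butyl{[(3S)-10-chlorodecan-3-yl]oxy}dimethylsilane | CC[C@H](O[Si](C)(C)C(C)(C)C)CCCCCCCCl | intermediate
6 | (R)-epichlorohydrin | ClC[C@H]1CO1 | starting material
7 | {(8S)-8-[(tert-butyldimethylsilyl)oxy]decyl}magnesium chloride | CC[C@H](O[Si](C)(C)C(C)(C)C)CCCCCCC[Mg]Cl | intermediate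
8 | (2R,11S)-11-[(tert-butyldimethylsilyl)oxy]-1-chlorotridecan-2-ol | ClC[C@H](O)CCCCCCCC[C@H](CC)O[Si](C)(C)C(C)(C)C | intermediate
9 | (2R)-2-{(9S)-9-[(tert-butyldimethylsilyl)oxy]undecyl}oxirane | C1[C@H](O1)CCCCCCCC[C@H](CC)O[Si](C)(C)C(C)(C)C | intermediate
10 | methyl propiolate | C#CC(=O)OC | starting material
11 | lithium methyl propiolate (methyl 3-lithioprop-2-ynoate) | [Li]C#CC(=O)OC | intermediate
12 | methyl (5R,14S)-14-[(tert-butyldimethylsilyl)oxy]-5-hydroxyhexadec-2-ynoate | COC(=O)C#CC[C@H](O)CCCCCCCC[C@H](CC)O[Si](C)(C)C(C)(C)C | intermediate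
13 | dimedone (5,5-dimethylcyclohexane-1,3-dione) | CC1(C)CC(=O)CC(=O)C1 | starting material
14 | 5,5-dimethyl-1,3-bis(trimethylsilyloxy)cyclohexa-1,3-diene | C[Si](C)(C)OC1=CC(O[Si](C)(C)C)=CC(C)(C)C1 | intermediate
15 | methyl (5R,14S)-14-[(tert-butyldimethylsilyl)oxy]-5-(trimethylsilyloxy)hexadec-2-ynoate | COC(=O)C#CC[C@H](O[Si](C)(C)C)CCCCCCCC[C@H](CC)O[Si](C)(C)C(C)(C)C | intermediate
16 | methyl 3-{(2R,11S)-11-[(tert-butyldimethylsilyl)oxy]-2-(trimethylsilyloxy)tridecyl}-8,8-dimethyl-1,6-bis(trimethylsilyloxy)bicyclo[2.2.2]octa-2,5-diene-2-carboxylate (bridgehead epimers) | COC(=O)C1=C(C[C@H](O[Si](C)(C)C)CCCCCCCC[C@H](CC)O[Si](C)(C)C(C)(C)C)C2C=C(O[Si](C)(C)C)C1(O[Si](C)(C)C)CC2(C)C | intermediate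
17 | methyl 2-{(2R,11S)-11-[(tert-butyldimethylsilyl)oxy]-2-(trimethylsilyloxy)tridecyl}-4,6-bis(trimethylsilyloxy)benzoate | COC(=O)c1c(O[Si](C)(C)C)cc(O[Si](C)(C)C)cc1C[C@H](O[Si](C)(C)C)CCCCCCCC[C@H](CC)O[Si](C)(C)C(C)(C)C | intermediate
18 | methyl 2-[(2R,11S)-2,11-dihydroxytridecyl]-4,6-dihydroxybenzoate | COC(=O)c1c(O)cc(O)cc1C[C@H](O)CCCCCCCC[C@H](CC)O | intermediate
19 | (3R)-6,8-dihydroxy-3-[(9S)-9-hydroxyundecyl]-3,4-dihydro-1H-isochromen-1-one | CC[C@H](O)CCCCCCCC[C@@H]1Cc2cc(O)cc(O)c2C(=O)O1 | target

## Step count and risk

Total: 6 steps. Longest linear sequence: 5 steps (1, 2, 3, 4, 6); step 5 is a one-step branch.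

**Step 6 (key step).**
- What may go wrong: the β-alkyl ynoate may be too weak a dienophile at temperatures the diene tolerates, so that thermal desilylation or oligomerisation of the diene outruns cycloaddition. A stepwise Mukaiyama–Michael addition without ring closure is the other escape. Incomplete lactonisation in methanol is a minor concern and is answered by the toluene stage.
- Fallback: from 9 to 19 with the arene bought. Commercial 1-bromo-3,5-bis(benzyloxy)benzene and Mg give 3,5-bis(benzyloxy)phenylmagnesium bromide F1. With CuI catalysis F1 opens 9 at the terminal carbon to give (2R,11S)-1-[3,5-bis(benzyloxy)phenyl]-11-[(tert-butyldimethylsilyl)oxy]tridecan-2-ol F2. NBS in MeCN should brominate the ring position between the side chain and a benzyloxy group, para to the other, giving (2R,11S)-1-[3,5-bis(benzyloxy)-2-bromophenyl]-11-[(tert-butyldimethylsilyl)oxy]tridecan-2-ol F3. Pd-catalysed carbonylative lactonisation (CO, Pd(OAc)2/dppf, Et3N, 100 °C) then gives (3R)-6,8-bis(benzyloxy)-3-{(9S)-9-[(tert-butyldimethylsilyl)oxy]undecyl}-3,4-dihydro-1H-isochromen-1-one F4. Hydrogenolysis over Pd/C in methanol containing HCl removes both benzyl ethers and the silyl ether in one operation and gives 19.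

**Step 3.**
- What may go wrong: slow magnesium insertion into the primary chloride, with Wurtz coupling. More seriously, direct displacement of chloride in 6 would compete with epoxide opening; that path leads to the epimeric epoxide and so erodes the purity at C3.
- Fallback: from 5 to 9, using 5 as the electrophile and resetting the centre by resolution. Finkelstein exchange (NaI, acetone) gives tert-butyl{[(3S)-10-iododecan-3-yl]oxy}dimethylsilane F5. Allylmagnesium bromide with catalytic Li2CuCl4 gives tert-butyldimethyl{[(3S)-tridec-12-en-3-yl]oxy}silane F6. mCPBA gives the epoxide as a mixture of C2 epimers, 2-{(9S)-9-[(tert-butyldimethylsilyl)oxy]undecyl}oxirane F7. Hydrolytic kinetic resolution with (salen)Co(III)OAc and 0.55 equiv of water, using the catalyst enantiomer that hydrolyses (2S)-alkyloxiranes (the (R,R)-catalyst is expected), leaves 9.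

**Step 4.**
- What may go wrong: decomposition of lithium propiolate above −78 °C, BF3-induced rearrangement of the epoxide to the aldehyde, or loss of the silyl ether, all of which lower conversion.
- Fallback: from 9 to 15, building the ynoate in two bonds. Lithium acetylide–ethylenediamine complex in DMSO opens 9 to (4R,13S)-13-[(tert-butyldimethylsilyl)oxy]pentadec-1-yn-4-ol F8. TMSCl/Et3N gives its trimethylsilyl ether, (4R,13S)-13-[(tert-butyldimethylsilyl)oxy]-4-(trimethylsilyloxy)pentadec-1-yne F9. Deprotonation with n-BuLi at −78 °C and quenching with methyl chloroformate gives 15, which enters step 6 after the BSA stage.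

## Further compounds

F1 | step 6 | 3,5-bis(benzyloxy)phenylmagnesium bromide | Br[Mg]c1cc(OCc2ccccc2)cc(OCc2ccccc2)c1
F2 | step 6 | (2R,11S)-1-[3,5-bis(benzyloxy)phenyl]-11-[(tert-butyldimethylsilyl)oxy]tridecan-2-ol | CC[C@H](O[Si](C)(C)C(C)(C)C)CCCCCCCC[C@@H](O)Cc1cc(OCc2ccccc2)cc(OCc2ccccc2)c1
F3 | step 6 | (2R,11S)-1-[3,5-bis(benzyloxy)-2-bromophenyl]-11-[(tert-butyldimethylsilyl)oxy]tridecan-2-ol | CC[C@H](O[Si](C)(C)C(C)(C)C)CCCCCCCC[C@@H](O)Cc1cc(OCc2ccccc2)cc(OCc2ccccc2)c1Br
F4 | step 6 | (3R)-6,8-bis(benzyloxy)-3-{(9S)-9-[(tert-butyldimethylsilyl)oxy]undecyl}-3,4-dihydro-1H-isochromen-1-one | CC[C@H](O[Si](C)(C)C(C)(C)C)CCCCCCCC[C@@H]1Cc2cc(OCc3ccccc3)cc(OCc3ccccc3)c2C(=O)O1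
F5 | step 3 | tert-butyl{[(3S)-10-iododecan-3-yl]oxy}dimethylsilane | CC[C@H](O[Si](C)(C)C(C)(C)C)CCCCCCCI
F6 | step 3 | tert-butyldimethyl{[(3S)-tridec-12-en-3-yl]oxy}silane | CC[C@H](O[Si](C)(C)C(C)(C)C)CCCCCCCCC=C
F7 | step 3 | 2-{(9S)-9-[(tert-butyldimethylsilyl)oxy]undecyl}oxirane (C2 epimers) | CC[C@H](O[Si](C)(C)C(C)(C)C)CCCCCCCCC1CO1
F8 | step 4 | (4R,13S)-13-[(tert-butyldimethylsilyl)oxy]pentadec-1-yn-4-ol | C#CC[C@H](O)CCCCCCCC[C@H](CC)O[Si](C)(C)C(C)(C)C
F9 | step 4 | (4R,13S)-13-[(tert-butyldimethylsilyl)oxy]-4-(trimethylsilyloxy)pentadec-1-yne | C#CC[C@H](O[Si](C)(C)C)CCCCCCCC[C@H](CC)O[Si](C)(C)C(C)(C)C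
A1 | alternative 1 | (2R,11S)-1-(3,5-dimethoxyphenyl)-11-[(tert-butyldimethylsilyl)oxy]tridecan-2-ol | CC[C@H](O[Si](C)(C)C(C)(C)C)CCCCCCCC[C@@H](O)Cc1cc(OC)cc(OC)c1
A2 | alternative 1 | (3R)-6,8-dimethoxy-3-{(9S)-9-[(tert-butyldimethylsilyl)oxy]undecyl}-3,4-dihydro-1H-isochromen-1-one | CC[C@H](O[Si](C)(C)C(C)(C)C)CCCCCCCC[C@@H]1Cc2cc(OC)cc(OC)c2C(=O)O1
A3 | alternative 2 | (3S)-tridec-12-yn-3-ol | CC[C@H](O)CCCCCCCCC#C
A4 | alternative 2 | 3-[(9S)-9-hydroxyundecyl]-6,8-dimethoxy-1H-isochromen-1-one | CC[C@H](O)CCCCCCCCC1=Cc2cc(OC)cc(OC)c2C(=O)O1
A5 | alternative 3 | 3,5-dimethoxybicyclo[4.2.0]octa-1,3,5-trien-7-one | COc1cc(OC)c2C(=O)Cc2c1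
A6 | alternative 3 | (10S)-10-[(tert-butyldimethylsilyl)oxy]dodecanal | CC[C@H](O[Si](C)(C)C(C)(C)C)CCCCCCCCC=O
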